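(The data are simulated for an exercise; scatter was added.)

Loading multiplied by hours is the unit I would count these flasks in, and I call that product the dose.

in all of them: starting material 0.20 M

| flask | catalyst | remark | time |
|---|---|---|---|
| alder | 0.46 mol% | run made earlier |  |
| larch | 0.87 mol% | run made earlier |  |
| cedar | 1.8 mol% | run made earlier |  |
| red | 0.4 mol% |  | 50 h |
| grey | 0.8 mol% |  | 50 h |
| blue | 2 mol% |  | 50 h |

- alder (time / h: target / %): 2.00: 20.6; 4.00: 26.4; 8.00: 29.2; 12.0: 31.5; 25.0: 22.3
- larch (time / h: target / %): 5.00: 22.9; 10.0: 25.8; 15.0: 23.0; 20.0: 18.1; 25.0: 15.5
- cedar (time / h: target / %): 2.00: 11.8; 6.00: 19.1; 12.0: 15.8; 20.0: 11.4; 25.0: 10.1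

(readings scatter by 1 percentage point)

- amount of target at the end, in percent of the starting material charged for red, grey, blue, in this order
- the course of these numbers from the first flask to the last (falls all the way / rises all the way / falls, then rises / rises, then falls / hardly changes)

- "hardly changes" means that all values lie within two and a half points (for a concentration: within two and a half percent of the largest)

My colleague and I read these runs differently. Once the rise is past, target falls in alder, larch and cedar. My view is that this loss is pseudo-first-order in target, with a rate constant in proportion to loading, so flasks at equal dose should hold equal target whatever their clocks say.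

The readings offer a test. Larch at 25.0 h and cedar at 12.0 h have nearly the same dose, although larch has run twice as long. They read 15.5 % and 15.8 %, a difference of 0.3 percentage points against a scatter of 1 point.

So I treat the tail as one curve in dose. Alder and cedar, both read at 25.0 h, stand at 22.3 % and 10.1 %, which gives 0.00946 h⁻¹ as the loss per dose, stated as the fall in the natural logarithm of target per hour at red's loading of 0.4 mol%. Stepping from alder's last reading by that loss, with each dose taken against red's loading, I reckon 18.2 % for red, 11.4 % for grey and 2.75 % for blue. Blue is the weak figure, since its final dose is twice cedar's last.

My colleague reads the same tails otherwise: “So loss of target looks first-order and roughly independent of catalyst.” The forecast is 10.5 %, 7.5 % and 4.2 %, and its course falls all the way. We agree on the direction and part on the size: my red is higher than the forecast and my blue is lower.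

The flasks give 18.0 %, 9.67 % and 2.50 %, and the course falls all the way.

    starting material ⇌ target (K = 1.40, k = 0.00350 min⁻¹)
    starting material + catalyst ⇌ isomer of the product + catalyst, rate k2*[starting material]*[catalyst] forward; the back reaction follows from the equilibrium constant (K = 1.20, k = 8.90 M⁻¹ min⁻¹)
    catalyst + target → catalyst + over-reaction product (k = 0.830 M⁻¹ min⁻¹)

Carried from 25.0 h to 50 h, the loss per dose takes blue from 8.16 % to 2.50 % and red from 25.4 % to 20.1 %, against 2.50 % and 18.0 % found. The forecast's single slope keeps its region in the tails of the earlier runs, up to 25.0 h, where its slopes were read. Blue shows one part of the loss, not the whole of it: without the conversion of target into over-reaction product on catalyst, blue's target at 50 h stands at 38.9 %, not 2.50 %.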